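- I counted turnovers.

the same everywhere: Ej 37 mM
- zeta: Xi 0.20 M; Qe 1.5 equiv; Rx 10 mol%; run made earlier
- eta: Xi 0.45 M; Qe 1.5 equiv; Rx 10 mol%; run made earlier
- alpha: Xi 0.30 M; Qe 1.5 equiv; Rx 5 mol%; run made earlier
- flask: Xi 0.30 M; Qe 1.50 equiv; Rx 10 mol%

| run | time / min | Dw / % |
|---|---|---|
| zeta | 6.00 | 5.0 |
| zeta | 12.0 | 10.8 |
| zeta | 20.0 | 16.4 |
| zeta | 25.0 | 19.1 |
| zeta | 30.0 | 23.0 |
| zeta | 40.0 | 27.7 |
| eta | 2.50 | 3.4 |
| eta | 8.00 | 14.3 |
| eta | 12.0 | 21.4 |
| eta | 20.0 | 31.9 |
| eta | 30.0 | 42.7 |
| eta | 40.0 | 51.2 |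
| alpha | 8.00 | 4.7 |
| alpha | 15.0 | 8.8 |
| alpha | 20.0 | 12.6 |
| alpha | 30.0 | 16.8 |
| alpha | 40.0 | 21.6 |

(readings scatter by 0.5 percentage points)



* apparent order in Qe when 20% of the Xi are converted (percent change of the rate of making Dw for one percent more Qe charged)

- The turnover frequency, in turnovers per minute per Rx charged, is the slope of Dw in percent of Xi over the Rx loading; across 20% conversion the zeta run gave 0.0660 min⁻¹ and the eta run 0.147 min⁻¹.
- Those two runs raised Xi, Qe and, at fixed loading, Rx together, so I defined the summed order as the percent change of turnover frequency for one percent more Xi and Qe at fixed equivalents and loading, with the rate taken as first order in Rx, and it read 0.985.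
- Taking the rate as first order in Rx and neither order as negative, I bounded the Qe order from below by zero and from above by 0.985.
- In the eta run the slope near 47.0% conversion was 0.580 of the slope across 20%, whereas a rate following Xi gave 0.663 and one following Qe gave 0.793, so the reading fell lower than either.
- Counting the working catalyst as unchanged between the two slopes and allowing two standard deviations of scatter, I lowered the upper bound to 0.245, and the summed order, carried from the zeta run, gave this flask a turnover frequency of 0.0984 min⁻¹.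
- The forecast put the order at 0.3, above my upper bound, in its words “with wide uncertainty”.
- The flask gave 0.022, inside my bracket.

    Xi + Rx ⇌ Wu (K = 4.10 L mol⁻¹, k = 0.590 L mol⁻¹ min⁻¹)
    Qe + Wu → Uj (k = 36.0 L mol⁻¹ min⁻¹)
    Uj → Xa + Ux (k = 4.50 min⁻¹)
    Ux → Rx + Dw (k = 2.00 min⁻¹)
    Rx + Ej ⇌ Ez (K = 61.0 L mol⁻¹, k = 0.500 L mol⁻¹ min⁻¹)

- With each reactant as charged, the rate per Wu of the Qe step was 970 h⁻¹, higher than the rate per Rx of the Xi step, 11 h⁻¹. This flask turned over at 0.103 min⁻¹ at 20% conversion, beside the 0.0984 min⁻¹ reckoned from 0.985. The alpha run, at 0.30 M like this flask but at half its loading, had the same 0.0984 min⁻¹ reckoned for it with the rate taken as first order in Rx, and its slope across 20% read 0.0900 min⁻¹.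

The data are simulated for an exercise, and the scatter is random.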